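**Strategy.** The route rests on one disconnection: both rings are opened at C4–C5 and C9–C10, and the C7=C8 olefin is traded for a C7 sulfone, which leads back to an open-chain C20 epoxy-triene. In the key step a titanocene(III)-triggered radical cascade closes rings A and B, sets C5, C9 and C10 from the preset C2 acetoxy/C3 oxirane pair, and ends by loss of the sulfonyl radical, which fixes the ring-B olefin at C7=C8. The feature exploited is the cis C2(OAc, equatorial)/C3(OH, axial) pair beside the C4 gem-dimethyl group of ring A: a free C4 radical tolerates the axial C3 oxygen. The precursor comes from two C10 halves joined at C6–C7 through the same sulfone.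

Key step: step 12

Remark: labdane numbering is used for the target and in the Why lines (ring A C1–C5/C10, ring B C5–C10, side chain C11–C16, C17 on C8, C18/C19 on C4, C20 on C10); the target is (2S,3R,5S,9R,10S,13E), an ent-labdane. Acyclic intermediates are named with their own locants.
Remark: the (R)-configured phosphoric acid is assumed to give the (R)-carbinol 9, by analogy with aryl and alkenyl aldehydes; if the sense is opposite, its enantiomer is used.
Remark: 17 and 18 are carried as mixtures of epimers at the sulfone-bearing carbon (C7), which is lost in step 12.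

Step 1
Reactants: 1 geranyl acetate
Product: 2 (2E,6E)-8-hydroxy-3,7-dimethylocta-2,6-dien-1-yl acetate
Conditions: SeO2 (cat.), t-BuOOH, salicylic acid (cat.), CH2Cl2, rt
Reagents that add atoms: tert-butyl hydroperoxide CC(C)(C)OO (terminal oxidant, oxygen relayed by catalytic SeO2)
Why: SeO2/t-BuOOH allylic oxidation (ene reaction then [2,3]-shift) should hydroxylate only the E-methyl group of the electron-richer 6,7-olefin, the 2,3-olefin being deactivated by the allylic acetate.

Step 2
Reactants: 2 (2E,6E)-8-hydroxy-3,7-dimethylocta-2,6-dien-1-yl acetate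
Product: 3 (2E,6E)-8-bromo-3,7-dimethylocta-2,6-dien-1-yl acetate
Conditions: CBr4, PPh3, CH2Cl2, 0 °C
Reagents that add atoms: carbon tetrabromide BrC(Br)(Br)Br
Why: Appel bromination converts the primary allylic alcohol by SN2 under neutral conditions, without allylic shift or loss of the acetate.

Step 3
Reactants: 3 (2E,6E)-8-bromo-3,7-dimethylocta-2,6-dien-1-yl acetate
Product: 4 (2E,6E)-3,7-dimethyl-8-(phenylsulfonyl)octa-2,6-dien-1-yl acetate
Conditions: PhSO2Na, DMF, rt
Reagents that add atoms: sodium benzenesulfinate [Na+].[O-]S(=O)c1ccccc1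
Why: The ambident sulfinate is alkylated at sulfur by the soft primary allylic bromide (SN2), which gives the allylic sulfone with both E olefins intact.

Step 4
Reactants: 4 (2E,6E)-3,7-dimethyl-8-(phenylsulfonyl)octa-2,6-dien-1-yl acetate
Product: 5 (2E,6E)-3,7-dimethyl-8-(phenylsulfonyl)octa-2,6-dien-1-ol
Conditions: K2CO3 (cat.), MeOH, rt
Reagents that add atoms: none
Why: Base-catalysed transesterification frees the C15 hydroxyl, because an acetate on the nucleophilic partner would not survive the carbanion chemistry of step 10.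

Step 5
Reactants: 6 3-methylbut-2-enal; 7 allenylboronic acid pinacol ester
Product: 9 (4R)-2-methylhept-2-en-6-yn-4-ol, via O-pinacolboryl ether 8 (not isolated)
Conditions: (R)-TRIP phosphoric acid (5 mol %), 4 Å MS, toluene, 0 °C; aqueous work-up
Reagents that add atoms: none
Why: Chiral phosphoric acid-catalysed propargylation of an aldehyde with an allenylboronate (closed six-membered SE2' transition state on the catalyst) should add 1,2 to the enal and set the future C2 carbinol centre as R, the configuration that step 9 inverts.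

Step 6
Reactants: 9 (4R)-2-methylhept-2-en-6-yn-4-ol
Product: 11 (2E,5R)-3,7-dimethylocta-2,6-diene-1,5-diol, via alkenylalane 10 (not isolated)
Conditions: Me3Al, Cp2ZrCl2 (0.25 equiv), CH2Cl2, 0 °C to rt; then n-BuLi, (CH2O)n, THF, −78 °C to rt; Rochelle salt work-up
Reagents that add atoms: trimethylaluminium C[Al](C)C; paraformaldehyde (as formaldehyde) C=O
Why: Negishi zirconium-catalysed carboalumination adds methyl and aluminium syn across the terminal alkyne with methyl on the internal carbon, and the derived alanate is trapped by formaldehyde with retention, which fixes the E geometry of the future C5=C10 olefin.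

Step 7
Reactants: 11 (2E,5R)-3,7-dimethylocta-2,6-diene-1,5-diol
Product: 13 (4R,6E)-8-chloro-2,6-dimethylocta-2,6-dien-4-ol, via allylic mesylate 12 (not isolated)
Conditions: MsCl (1.05 equiv), 2,4,6-collidine, LiCl, DMF, 0 °C
Reagents that add atoms: lithium chloride [Li+].[Cl-]
Why: Collington–Meyers chlorination (mesylation, then chloride displacement in DMF) should take the unhindered primary allylic hydroxyl ahead of the secondary one and proceeds without allylic shift.

Step 8
Reactants: 13 (4R,6E)-8-chloro-2,6-dimethylocta-2,6-dien-4-ol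
Product: 14 (1R,3E)-5-chloro-1-[(2S)-3,3-dimethyloxiran-2-yl]-3-methylpent-3-en-1-ol
Conditions: mCPBA, NaHCO3, CH2Cl2, 0 °C
Reagents that add atoms: 3-chloroperoxybenzoic acid OOC(=O)c1cccc(Cl)c1
Why: Hydroxyl-directed peracid epoxidation (Henbest type): A(1,3) strain with the Z-methyl fixes the reactive conformer, so oxygen is delivered syn to the hydroxyl to give the threo epoxy alcohol (new oxirane centre S), while the chloride-bearing olefin is deactivated.

Step 9
Reactants: 14 (1R,3E)-5-chloro-1-[(2S)-3,3-dimethyloxiran-2-yl]-3-methylpent-3-en-1-ol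
Product: 15 (1S,3E)-5-chloro-1-[(2S)-3,3-dimethyloxiran-2-yl]-3-methylpent-3-en-1-yl acetate
Conditions: AcOH, PPh3, DIAD, THF, 0 °C to rt
Reagents that add atoms: acetic acid CC(=O)O
Why: Mitsunobu esterification inverts the carbinol by SN2 and so turns the threo alcohol into the erythro acetate (carbinol S), the relationship that becomes the cis C2/C3 pair of ring A.

Step 10
Reactants: 5 (2E,6E)-3,7-dimethyl-8-(phenylsulfonyl)octa-2,6-dien-1-ol; 15 (1S,3E)-5-chloro-1-[(2S)-3,3-dimethyloxiran-2-yl]-3-methylpent-3-en-1-yl acetate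
Product: 17 (2E,6E,10E,13S,14S)-14,15-epoxy-1-hydroxy-3,7,11,15-tetramethyl-8-(phenylsulfonyl)hexadeca-2,6,10-trien-13-yl acetate (epimers at C8 of the chain), via dilithiated sulfone 16 (not isolated)
Conditions: 5, n-BuLi (2.05 equiv), THF–DMPU, −78 °C; then 15, −78 to −40 °C; aq. NH4Cl
Reagents that add atoms: none
Why: Alkylation of the α-sulfonyl allylic carbanion of the O,C-dianion (Julia/Biellmann-type terpenoid coupling) with the primary allylic chloride forms C6–C7 by SN2 with all olefin geometries retained; allylic halides that carry an acetate are established electrophiles for sulfonyl carbanions at low temperature, and the new sulfone-bearing centre needs no control.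

Step 11
Reactants: 17 (2E,6E,10E,13S,14S)-14,15-epoxy-1-hydroxy-3,7,11,15-tetramethyl-8-(phenylsulfonyl)hexadeca-2,6,10-trien-13-yl acetate
Product: 18 (2E,6E,10E,13S,14S)-14,15-epoxy-3,7,11,15-tetramethyl-8-(phenylsulfonyl)hexadeca-2,6,10-triene-1,13-diyl diacetate (epimers at C8 of the chain)
Conditions: Ac2O, pyridine, DMAP (cat.), CH2Cl2, 0 °C
Reagents that add atoms: acetic anhydride CC(=O)OC(C)=O
Why: Standard pyridine/DMAP acylation of the primary allylic alcohol installs the C15 acetate before the cascade.

Step 12
Reactants: 18 (2E,6E,10E,13S,14S)-14,15-epoxy-3,7,11,15-tetramethyl-8-(phenylsulfonyl)hexadeca-2,6,10-triene-1,13-diyl diacetate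
Product: 20 (2S,3R,5S,9R,10S,13E)-3-hydroxylabda-7,13-diene-2,15-diyl diacetate (target CNP0254679.1), via 3-O-trimethylsilyl ether 19 (not isolated)
Conditions: Cp2TiCl2 (0.3 equiv), Mn dust, TMSCl, 2,4,6-collidine, THF (0.01 M), rt, slow addition of 18; then 1 M HCl, THF
Reagents that add atoms: none
Why: Proposed new method: Cp2Ti(III)Cl opens the trisubstituted oxirane by single-electron transfer at the tertiary C4–O bond; the C4 radical closes ring A by 6-endo-trig attack on C5 of the E C5=C10 olefin, the C10 radical closes ring B by 6-endo-trig attack on C9 of the allylic sulfone, and the tertiary C8 radical, which lies β to sulfur, expels PhSO2• (reduced to sulfinate by a second Ti(III)), so the olefin can only appear at C7=C8. The closest known reactions are titanocene(III) epoxypolyene bicyclisations, which end by titanium capture and β-hydride loss to give mainly exocyclic olefins, and radical allylations with allyl sulfones (SH2'); neither a sulfone-terminated variant nor a 2-acyloxy epoxide substrate is precedented. C5, C10 and C9 follow from the chair–chair array of the two E olefins (anti addition across C5=C10, side chain equatorial at C9), and their absolute sense from the chair in which the C2 acetate is equatorial, since the other chair would place it 1,3-diaxial to the C10 methyl and a C4 methyl. C2 and C3 are untouched, and because the C4 radical is not tied to the breaking C–O bond the C3 oxygen can sit axial, which a concerted epoxonium opening would not allow. Both C7 epimers of 18 should converge, directly by β-scission when sulfur is axial or after titanium capture of the C8 radical and β-elimination of sulfinate. The step needs 6-endo over 5-exo closure (secured by the trisubstituted olefins) and ring closure faster than reduction of the tertiary radicals (secured by their slow capture by the bulky Ti(III) and by high dilution); silyl ether 19 is cleaved in the acidic work-up.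

**Compound list**

1 | geranyl acetate, (2E)-3,7-dimethylocta-2,6-dien-1-yl acetate | CC(C)=CCC/C(C)=C/COC(C)=O | starting material
2 | (2E,6E)-8-hydroxy-3,7-dimethylocta-2,6-dien-1-yl acetate | OC/C(C)=C/CC/C(C)=C/COC(C)=O | intermediate
3 | (2E,6E)-8-bromo-3,7-dimethylocta-2,6-dien-1-yl acetate | BrC/C(C)=C/CC/C(C)=C/COC(C)=O | intermediate
4 | (2E,6E)-3,7-dimethyl-8-(phenylsulfonyl)octa-2,6-dien-1-yl acetate | O=S(=O)(C/C(C)=C/CC/C(C)=C/COC(C)=O)c1ccccc1 | intermediate
5 | (2E,6E)-3,7-dimethyl-8-(phenylsulfonyl)octa-2,6-dien-1-ol | O=S(=O)(C/C(C)=C/CC/C(C)=C/CO)c1ccccc1 | intermediate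
6 | 3-methylbut-2-enal | CC(C)=CC=O | starting material
7 | allenylboronic acid pinacol ester, 4,4,5,5-tetramethyl-2-(propa-1,2-dien-1-yl)-1,3,2-dioxaborolane | C=C=CB1OC(C)(C)C(C)(C)O1 | starting material
8 | O-pinacolboryl ether of 9 (not isolated) | CC(C)=C[C@H](OB1OC(C)(C)C(C)(C)O1)CC#C | intermediate
9 | (4R)-2-methylhept-2-en-6-yn-4-ol | CC(C)=C[C@H](O)CC#C | intermediate
10 | (E)-alkenyl(dimethyl)alane of 9, O-aluminated (not isolated) | CC(C)=C[C@H](O[Al](C)C)C/C(C)=C/[Al](C)C | intermediate
11 | (2E,5R)-3,7-dimethylocta-2,6-diene-1,5-diol | CC(C)=C[C@H](O)C/C(C)=C/CO | intermediate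
12 | (2E,5R)-5-hydroxy-3,7-dimethylocta-2,6-dien-1-yl methanesulfonate (not isolated) | CC(C)=C[C@H](O)C/C(C)=C/COS(C)(=O)=O | intermediate
13 | (4R,6E)-8-chloro-2,6-dimethylocta-2,6-dien-4-ol | CC(C)=C[C@H](O)C/C(C)=C/CCl | intermediate
14 | (1R,3E)-5-chloro-1-[(2S)-3,3-dimethyloxiran-2-yl]-3-methylpent-3-en-1-ol (threo) | CC1(C)O[C@H]1[C@H](O)C/C(C)=C/CCl | intermediate
15 | (1S,3E)-5-chloro-1-[(2S)-3,3-dimethyloxiran-2-yl]-3-methylpent-3-en-1-yl acetate (erythro) | CC1(C)O[C@H]1[C@@H](OC(C)=O)C/C(C)=C/CCl | intermediate
16 | O,C-dilithio derivative of 5 (not isolated) | O=S(=O)(C([Li])/C(C)=C/CC/C(C)=C/CO[Li])c1ccccc1 | intermediate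
17 | (2E,6E,10E,13S,14S)-14,15-epoxy-1-hydroxy-3,7,11,15-tetramethyl-8-(phenylsulfonyl)hexadeca-2,6,10-trien-13-yl acetate, C8 epimers | CC1(C)O[C@H]1[C@@H](OC(C)=O)C/C(C)=C/CC(S(=O)(=O)c1ccccc1)/C(C)=C/CC/C(C)=C/CO | intermediate
18 | (2E,6E,10E,13S,14S)-14,15-epoxy-3,7,11,15-tetramethyl-8-(phenylsulfonyl)hexadeca-2,6,10-triene-1,13-diyl diacetate, C8 epimers | CC1(C)O[C@H]1[C@@H](OC(C)=O)C/C(C)=C/CC(S(=O)(=O)c1ccccc1)/C(C)=C/CC/C(C)=C/COC(C)=O | intermediate
19 | 3-O-trimethylsilyl ether of 20 (not isolated) | CC(=O)OC/C=C(\C)CC[C@@H]1C(C)=CC[C@@H]2C(C)(C)[C@@H](O[Si](C)(C)C)[C@@H](OC(C)=O)C[C@@]12C | intermediate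
20 | (2S,3R,5S,9R,10S,13E)-3-hydroxylabda-7,13-diene-2,15-diyl diacetate (CNP0254679.1) | CC(=O)OC/C=C(\C)CC[C@@H]1C(C)=CC[C@@H]2C(C)(C)[C@@H](O)[C@@H](OC(C)=O)C[C@@]12C | target

**Step count and risks**

Total step count: 12. Longest linear sequence: 8 steps (steps 5–12, from 6 and 7).

Steps most likely to fail:

1. Step 12 (Proposed new method). The sulfonyl group may not be expelled cleanly: the tertiary C8 radical could be captured by titanium and lose hydride toward C17, or be reduced. Sulfonyl radicals could also shift the allylic sulfone of unreacted 18 by 1,3-transposition, and facial control by the C2 acetate could be incomplete. The fallback sets the olefin after a conventional titanocene cyclisation, using known chemistry only. It sets out from 17: buffered sodium amalgam (Na2HPO4, MeOH, −20 °C) removes the sulfone to give (2E,6E,10E,13S,14S)-14,15-epoxy-1-hydroxy-3,7,11,15-tetramethylhexadeca-2,6,10-trien-13-yl acetate F1. Acetylation (Ac2O, pyridine) gives the epoxy diacetate F2. The established Cp2TiCl epoxypolyene bicyclisation (Cp2TiCl2, Mn, TMSCl, collidine, THF; acidic work-up), which ends by titanium capture and β-hydride loss, should give the exocyclic olefin (2S,3R,5S,9R,10S,13E)-3-hydroxylabda-8(17),13-diene-2,15-diyl diacetate F3. Isomerisation of the exocyclic olefin into the ring (RhCl3·3H2O, EtOH, 70 °C) comes back to the route at 20; the Δ8 isomer expected alongside would be removed on AgNO3-impregnated silica.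

2. Step 10. The acetate of 15 may be transferred to the alkoxide or carbanion of 16, or the oxirane may be attacked, before C-alkylation takes place. The fallback joins the halves before acetate and oxirane exist. It sets out from 5 and 13: dianion 16 (from 5) is alkylated with the lithium alkoxide of chloro alcohol 13 (n-BuLi, THF, −78 °C) to give (2E,6E,10E,13R)-3,7,11,15-tetramethyl-8-(phenylsulfonyl)hexadeca-2,6,10,14-tetraene-1,13-diol F4. Selective acetylation of the primary allylic hydroxyl (Ac2O, pyridine, 0 °C) gives the monoacetate F5. Hydroxyl-directed epoxidation (VO(acac)2, t-BuOOH, CH2Cl2) gives the threo epoxy alcohol F6. Mitsunobu inversion with acetic acid (PPh3, DIAD) comes back to the route at 18.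

3. Step 9. Inversion may be incomplete through ionisation with participation of the neighbouring oxirane, SN2' or elimination, and the allylic chloride may quaternise the phosphine. The fallback inverts by oxidation and reduction. It sets out from 14: Dess–Martin oxidation (NaHCO3, CH2Cl2) gives (3E)-5-chloro-1-[(2R)-3,3-dimethyloxiran-2-yl]-3-methylpent-3-en-1-one F7. Chelation-controlled reduction of the α,β-epoxy ketone with Zn(BH4)2 (Et2O, −20 °C) should give the erythro alcohol (1S,3E)-5-chloro-1-[(2S)-3,3-dimethyloxiran-2-yl]-3-methylpent-3-en-1-ol F8. Acetylation (Ac2O, pyridine) comes back to the route at 15.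

Further compounds
F1 | step 12 | (2E,6E,10E,13S,14S)-14,15-epoxy-1-hydroxy-3,7,11,15-tetramethylhexadeca-2,6,10-trien-13-yl acetate | CC1(C)O[C@H]1[C@@H](OC(C)=O)C/C(C)=C/CC/C(C)=C/CC/C(C)=C/CO
F2 | step 12 | (2E,6E,10E,13S,14S)-14,15-epoxy-3,7,11,15-tetramethylhexadeca-2,6,10-triene-1,13-diyl diacetate | CC1(C)O[C@H]1[C@@H](OC(C)=O)C/C(C)=C/CC/C(C)=C/CC/C(C)=C/COC(C)=O
F3 | step 12 | (2S,3R,5S,9R,10S,13E)-3-hydroxylabda-8(17),13-diene-2,15-diyl diacetate | CC(=O)OC/C=C(\C)CC[C@@H]1C(=C)CC[C@@H]2C(C)(C)[C@@H](O)[C@@H](OC(C)=O)C[C@@]12C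
F4 | step 10 | (2E,6E,10E,13R)-3,7,11,15-tetramethyl-8-(phenylsulfonyl)hexadeca-2,6,10,14-tetraene-1,13-diol (C8 epimers) | CC(C)=C[C@H](O)C/C(C)=C/CC(S(=O)(=O)c1ccccc1)/C(C)=C/CC/C(C)=C/CO
F5 | step 10 | (2E,6E,10E,13R)-13-hydroxy-3,7,11,15-tetramethyl-8-(phenylsulfonyl)hexadeca-2,6,10,14-tetraen-1-yl acetate (C8 epimers) | CC(C)=C[C@H](O)C/C(C)=C/CC(S(=O)(=O)c1ccccc1)/C(C)=C/CC/C(C)=C/COC(C)=O
F6 | step 10 | (2E,6E,10E,13R,14S)-14,15-epoxy-13-hydroxy-3,7,11,15-tetramethyl-8-(phenylsulfonyl)hexadeca-2,6,10-trien-1-yl acetate (C8 epimers) | CC1(C)O[C@H]1[C@H](O)C/C(C)=C/CC(S(=O)(=O)c1ccccc1)/C(C)=C/CC/C(C)=C/COC(C)=O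
F7 | step 9 | (3E)-5-chloro-1-[(2R)-3,3-dimethyloxiran-2-yl]-3-methylpent-3-en-1-one | CC1(C)O[C@H]1C(=O)C/C(C)=C/CCl
F8 | step 9 | (1S,3E)-5-chloro-1-[(2S)-3,3-dimethyloxiran-2-yl]-3-methylpent-3-en-1-ol | CC1(C)O[C@H]1[C@@H](O)C/C(C)=C/CCl
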